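**Plan**

1. Numbering: decalin C1–C10 (labdane style), chain C11–C16, butenolide C16–C19 (ring O on C16, C19 = carbonyl), C20 = methyl on C17, C21 = exo-methylene on C13, C22 = methyl on C8, C23 = 4α carbon (CHO), C24 = 4β-methyl, C25 = methyl on C10; β is the face of C25.
2. Enabling feature: ring B carries oxygen at C6 para to the chain-bearing C9, which sits next to quaternary C10. This is the pattern left by a [4+2] addition of a 2-siloxydiene C7=C6–C5=C10 (on ring A) to an enal C8=C9–C11.
3. Cuts: C12–C13 (B-alkyl Suzuki) separates decalin and side chain; ring B is cut at C7–C8 and C9–C10; the C23 aldehyde goes back to a methyl C–H; in the side chain C17=C18 (metathesis), C16–C17 and C13–C21 (Grignard additions to L-tartrate-derived amides).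
4. Forward: ring A is β-cyclocitral; ring B closes in the cycloaddition; the C8 and C6 hydroxyls follow via enone, epoxide and reductions; C23 is oxidised by nitrite photolysis; the dioxolane–butenolide enol triflate is built from L-tartrate (butenolide ring last) and joined at C12–C13; one acid step unmasks the target.
5. Stereo: C10 from the chiral oxazaborolidinium catalyst; C9 from the cycloaddition geometry (equatorial); C5 by equilibration; C8 by α-face epoxidation; C6 by dissolving-metal reduction; C4 by proximity of the 6α oxygen to the equatorial methyl; C14/C15 from L-tartaric acid; C16 by Felkin–Anh reduction.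

Key step: step 4

Remark: a 6α-hydroxy C23 aldehyde can close to a 6,23-lactol; the target is taken as the open form drawn, and step 23 releases this ring–chain pair.
Remark: the sense of induction in step 4 is assigned from the accepted binding model of cationic oxazaborolidines (enal s-trans, formyl C–H···O contact, rear face covered by a phenyl group), and the exo mode is assumed.
Remark: 3 is racemic and 25 is the commercial E/Z mixture; both elements disappear (steps 2 and 21).

**Route**

Step 1
Reactants: 1 β-cyclocitral; 2 methylmagnesium bromide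
Product: 3 1-(2,6,6-trimethylcyclohex-1-en-1-yl)ethanol (racemic)
Conditions: MeMgBr, THF, 0 °C; aq. NH4Cl
Reagents that add atoms: none
Why: 1,2-addition of the Grignard reagent to the hindered enal should give the allylic carbinol, whose stereocentre is removed in step 2.

Step 2
Reactants: 3 1-(2,6,6-trimethylcyclohex-1-en-1-yl)ethanol
Product: 4 1-(2,6,6-trimethylcyclohex-1-en-1-yl)ethanone
Conditions: Dess–Martin periodinane, NaHCO3, CH2Cl2, rt
Reagents that add atoms: none
Why: Dess–Martin oxidation of the secondary allylic alcohol should give the methyl ketone under neutral conditions that leave the tetrasubstituted alkene in place.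

Step 3
Reactants: 4 1-(2,6,6-trimethylcyclohex-1-en-1-yl)ethanone
Product: 5 triisopropyl{[1-(2,6,6-trimethylcyclohex-1-en-1-yl)ethenyl]oxy}silane (siloxydiene C7=C6(OSi)–C5=C10)
Conditions: i-Pr3SiOTf, Et3N, CH2Cl2, 0 °C to rt
Reagents that add atoms: triisopropylsilyl trifluoromethanesulfonate, CC(C)[Si](C(C)C)(C(C)C)OS(=O)(=O)C(F)(F)F
Why: soft enolisation with silyl triflate and amine takes place at the acetyl methyl group, the only α-position bearing hydrogen, giving the cross-conjugated 2-siloxydiene, and the triisopropylsilyl group is chosen for its resistance to the acidic catalyst of step 4.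

Step 4
Reactants: 5 siloxydiene; 6 (E)-crotonaldehyde
Product: 7 cycloadduct aldehyde (ring B with C5=C6 silyl enol ether, 6-OSi(i-Pr)3, 8α-methyl, 9β-CHO, 10β-methyl; 8R,9S,10R)
Conditions: 20 mol % N-protonated (S)-3,3-diphenyl-1-(o-tolyl)tetrahydro-1H,3H-pyrrolo[1,2-c][1,3,2]oxazaborole bis(trifluoromethylsulfonyl)imide (C24H25BNO+ C2F6NO4S2−, from (S)-α,α-diphenylprolinol, tri-o-tolylboroxine and HN(SO2CF3)2), 6 (3 equiv), CH2Cl2, −78 to −40 °C
Reagents that add atoms: none
Why: Proposed new method: the N-protonated oxazaborolidine binds the formyl oxygen of s-trans 6 (formyl C–H···O contact to the ring oxygen, one phenyl group stacked under the enal), C7 of the electron-rich siloxydiene adds to C8 and C9 then bonds to the fully substituted C10, either through one highly asynchronous [4+2] transition state or, in the limit, as a Mukaiyama–Michael addition followed by 6-endo-trig collapse of the boron enolate onto the siloxyallyl cation. The closest known reactions are the cationic oxazaborolidine-catalysed Diels–Alder additions of 2-siloxybutadienes to enals and the aluminium Lewis acid-promoted cycloadditions of hindered 1-(1-siloxyvinyl)cyclohexenes to enones, whereas the union of this diene, a chiral catalyst and a β-substituted enal is without precedent. Ring B closes as the six-membered cycloaddition ring by forming C7–C8 and C9–C10 (a double Michael closure in the stepwise limit). C10 is fixed by the catalyst, whose (S) form leaves the C9 Re/C8 Si face of the enal open, together with the exo placement of the formyl group, which keeps the catalyst-bound carbonyl away from ring A and its gem-dimethyl group; C8 and C9 follow from the E geometry of 6 (methyl and formyl trans), C9 remains correctable by enolisation and C8 is erased in step 7. The step needs para regiochemistry, secured by the 2-siloxy group that makes C7 the nucleophilic terminus, and a single enal face and topology, secured by the shielding phenyl group and by the steric demand of ring A; the triisopropylsilyl group suppresses silyl transfer and protodesilylation by the acidic catalyst.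

Step 5
Reactants: 7 cycloadduct aldehyde
Product: 8 9β-vinyl silyl enol ether (C11=C12 in place of the formyl group)
Conditions: Ph3PCH3Br, KN(SiMe3)2, THF, 0 °C; then 7, −78 to 0 °C
Reagents that add atoms: methyltriphenylphosphonium bromide, C[P+](c1ccccc1)(c1ccccc1)c1ccccc1.[Br-]
Why: Wittig methylenation of the neopentyl-type aldehyde should outrun enolisation at low temperature, so C9 is kept and then locked, and the vinyl group is the later hydroboration handle.

Step 6
Reactants: 8 9β-vinyl silyl enol ether
Product: 9 trans-decalin-6-one (5α-H, 8α-methyl, 9β-vinyl, 10β-methyl, 4,4-dimethyl)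
Conditions: HF·pyridine, THF, 0 °C to rt; then NaOMe (cat.), MeOH, rt
Reagents that add atoms: none
Why: protodesilylation of the silyl enol ether gives the C6 ketone and base equilibration at C5 (α to the ketone) should give the trans ring fusion, the more stable one in 6-oxo steroids and labdanes.

Step 7
Reactants: 9 trans-decalin-6-one
Product: 11 7-en-6-one (C7=C8 enone, 8-methyl, 9β-vinyl), via trimethylsilyl enol ether 10 (not isolated)
Conditions: LiN(i-Pr)2, THF, −78 °C; Me3SiCl; then Pd(OAc)2 (1.1 equiv), MeCN, rt
Reagents that add atoms: chlorotrimethylsilane, C[Si](C)(C)Cl (its atoms are in 10 only)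
Why: kinetic deprotonation occurs at the C7 methylene and not at the shielded C5 methine, and Saegusa–Ito oxidation of the silyl enol ether (β-hydride elimination toward C8) should give the enone and erase the C8 stereocentre.

Step 8
Reactants: 11 7-en-6-one
Product: 12 7α,8α-epoxy-6-ketone
Conditions: H2O2 (30 % aq.), NaOH, MeOH, 0 °C
Reagents that add atoms: hydrogen peroxide, OO
Why: in this Weitz–Scheffer nucleophilic epoxidation the hydroperoxide should add to C8 from the α face, away from the axial C10 methyl and the β vinyl group, which sets C7 and C8.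

Step 9
Reactants: 12 7α,8α-epoxy-6-ketone
Product: 13 8α-hydroxy-6-ketone (8β-methyl)
Conditions: SmI2 (2.2 equiv), THF/MeOH, −90 °C
Reagents that add atoms: none
Why: reductive opening of the α,β-epoxy ketone by SmI2 cleaves the C7–O bond through the ketyl and leaves the tertiary 8α-alcohol with C8 untouched.

Step 10
Reactants: 13 8α-hydroxy-6-ketone
Product: 14 8α-triethylsilyloxy-6-ketone
Conditions: Et3SiOTf, 2,6-lutidine, CH2Cl2, −78 °C
Reagents that add atoms: triethylsilyl trifluoromethanesulfonate, CC[Si](CC)(CC)OS(=O)(=O)C(F)(F)F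
Why: silylation of the tertiary alcohol with the silyl triflate masks it against nitrosation in step 12 and against retro-aldol cleavage in step 11.

Step 11
Reactants: 14 8α-triethylsilyloxy-6-ketone
Product: 15 6α-alcohol (8α-OSiEt3)
Conditions: Li, NH3(l), THF, MeOH, −78 °C; NH4Cl
Reagents that add atoms: none
Why: dissolving-metal reduction of the hindered ketone should give the thermodynamically favoured equatorial 6α-alcohol (hydride reagents would attack the α face and give the axial epimer), while the isolated vinyl group and the silyl ether are inert.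

Step 12
Reactants: 15 6α-alcohol
Product: 18 6α-hydroxy C23 oxime (4α-CH=NOH, 4β-methyl), via nitrite ester 16 (not isolated), via C-nitroso alcohol 17 (not isolated)
Conditions: NOCl, pyridine, −30 °C; hν (Hg lamp, Pyrex), benzene, 10 °C; then i-PrOH, reflux
Reagents that add atoms: nitrosyl chloride, O=NCl
Why: in this Barton nitrite ester reaction the 6α-alkoxy radical abstracts hydrogen through a six-membered transition state from the equatorial 4α-methyl group (peri to the equatorial 6α oxygen), the C23 radical recombines with NO and the nitroso compound tautomerises to the oxime, which makes C4 a stereocentre with the oxidised carbon α.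

Step 13
Reactants: 18 6α-hydroxy C23 oxime
Product: 19 6α,23-lactol (cyclic hemiacetal of the 6α-hydroxy C23 aldehyde, C23 epimers)
Conditions: NaNO2, AcOH/H2O, 10 °C
Reagents that add atoms: water, O
Why: nitrosative deoximation with nitrous acid, the classical release of an aldehyde after nitrite photolysis, frees the C23 aldehyde, which is trapped by the 6α-hydroxyl as the five-membered lactol.

Step 14
Reactants: 19 6α,23-lactol
Product: 20 23-methoxy-6α,23-epoxide (methyl lactol acetal, C23 epimers)
Conditions: MeOH, PPTS (cat.), 4 Å MS, rt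
Reagents that add atoms: methanol, CO
Why: acid-catalysed acetalisation of the lactol masks the aldehyde and the 6α-hydroxyl in one group that is inert to borane and base.

Step 15
Reactants: 21 dimethyl (4R,5R)-2,2-dimethyl-1,3-dioxolane-4,5-dicarboxylate (from L-tartaric acid)
Product: 22 (4R,5R)-N4,N5-dimethoxy-N4,N5,2,2-tetramethyl-1,3-dioxolane-4,5-dicarboxamide
Conditions: MeNHOMe·HCl, i-PrMgCl, THF, −20 °C
Reagents that add atoms: N,O-dimethylhydroxylamine hydrochloride, CNOC.Cl
Why: aminolysis of both esters by the magnesium amide gives the C2-symmetric bis(Weinreb amide) without touching the stereocentres (C14, C15).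

Step 16
Reactants: 22 bis(Weinreb amide); 2 methylmagnesium bromide
Product: 23 (4R,5R)-5-acetyl-N-methoxy-N,2,2-trimethyl-1,3-dioxolane-4-carboxamide
Conditions: MeMgBr (1.1 equiv), THF, −15 °C; aq. NH4Cl
Reagents that add atoms: none
Why: one equivalent of Grignard reagent adds once to the bis(Weinreb amide), whose magnesium chelate resists further addition, and by C2 symmetry either amide gives the same methyl ketone (C13, C21).

Step 17
Reactants: 23 methyl ketone amide
Product: 24 1-[(4R,5R)-5-[methoxy(methyl)carbamoyl]-2,2-dimethyl-1,3-dioxolan-4-yl]ethenyl trifluoromethanesulfonate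
Conditions: KN(SiMe3)2, THF, −78 °C; PhNTf2
Reagents that add atoms: N-phenylbis(trifluoromethanesulfonimide), O=S(=O)(N(c1ccccc1)S(=O)(=O)C(F)(F)F)C(F)(F)F
Why: kinetic enolisation occurs at the methyl group and not at the alkoxy-bearing methine, and O-triflation gives the 1,1-disubstituted enol triflate that carries the future exo-methylene carbon C21.

Step 18
Reactants: 24 enol triflate amide; 25 1-methyl-1-propenylmagnesium bromide (E/Z mixture)
Product: 26 enol triflate enone (C16 ketone bearing the 1-methylpropenyl group)
Conditions: 25 (1.5 equiv), THF, −40 to 0 °C; cold aq. citric acid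
Reagents that add atoms: none
Why: in this Weinreb ketone synthesis the alkenyl Grignard reagent adds once to the amide and, in the absence of a transition-metal catalyst, should leave the enol triflate alone.

Step 19
Reactants: 26 enol triflate enone
Product: 27 allylic alcohol (C16–OH syn to C15–O, the configuration of the target)
Conditions: LiBH(s-Bu)3, THF, −78 °C
Reagents that add atoms: none
Why: Felkin–Anh 1,2-reduction by the bulky borohydride, with the C15–O bond antiperiplanar to the incoming hydride, should give the 15,16-syn alcohol and so set C16.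

Step 20
Reactants: 27 allylic alcohol; 28 acryloyl chloride
Product: 29 acrylate ester of 27
Conditions: i-Pr2NEt, DMAP (cat.), CH2Cl2, −20 to 0 °C
Reagents that add atoms: none
Why: O-acylation of the secondary allylic alcohol installs C18 and C19 as the acrylate.

Step 21
Reactants: 29 acrylate ester
Product: 30 butenolide enol triflate (4-methyl-2(5H)-furanone joined at C16 to the dioxolane carrying the 1-(triflyloxy)vinyl group)
Conditions: second-generation Grubbs catalyst (H2IMes)(PCy3)Cl2Ru=CHPh (10 mol %), toluene, 80 °C
Reagents that add atoms: none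
Why: ring-closing metathesis between the acrylate and the 1-methylpropenyl group closes the five-membered butenolide (C17=C18) with loss of propene, while the electron-poor enol triflate alkene stays out and C16 is untouched.

Step 22
Reactants: 20 methyl lactol acetal; 30 butenolide enol triflate
Product: 32 protected coupling product (C12–C13 joined, C13=C21 exo-methylene), via B-alkyl-9-BBN 31 (not isolated)
Conditions: 9-BBN, THF, rt; then aq. K3PO4 (3 M), 30, Pd(dppf)Cl2·CH2Cl2 (10 mol %), AsPh3, DMF, rt
Reagents that add atoms: 9-borabicyclo[3.3.1]nonane, B1C2CCCC1CCC2 (its atoms are in 31 only)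
Why: B-alkyl Suzuki–Miyaura coupling, in which anti-Markovnikov hydroboration of the vinyl group gives the primary borane that couples with the enol triflate, joins the fragments at C12–C13 and creates the exo-methylene unit.

Step 23
Reactants: 32 protected coupling product
Product: 33 target CNP0156243.1 (4R,5R,6S,8R,9R,10S,14S,15R,16R)
Conditions: AcOH/H2O (4:1), 45 °C
Reagents that add atoms: water, O
Why: mild aqueous acid should hydrolyse the acetonide, the tertiary triethylsilyl ether and the methyl lactol acetal in one operation, releasing the 14,15-diol, the 8α-alcohol and the 6α-hydroxy aldehyde without harming the butenolide or the allylic alcohol.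

**Compound list**

1 | β-cyclocitral (2,6,6-trimethylcyclohex-1-ene-1-carbaldehyde) | CC1=C(C=O)C(C)(C)CCC1 | starting material
2 | methylmagnesium bromide | C[Mg]Br | starting material
3 | 1-(2,6,6-trimethylcyclohex-1-en-1-yl)ethanol (racemic) | CC(O)C1=C(C)CCCC1(C)C | intermediate
4 | 1-(2,6,6-trimethylcyclohex-1-en-1-yl)ethanone | CC(=O)C1=C(C)CCCC1(C)C | intermediate
5 | triisopropyl{[1-(2,6,6-trimethylcyclohex-1-en-1-yl)ethenyl]oxy}silane | C=C(O[Si](C(C)C)(C(C)C)C(C)C)C1=C(C)CCCC1(C)C | intermediate
6 | (E)-crotonaldehyde | C/C=C/C=O | starting material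
7 | cycloadduct aldehyde (C5=C6 silyl enol ether, 8α-methyl, 9β-CHO, 10β-methyl; 8R,9S,10R) | O=C[C@@H]1[C@@]2(C)CCCC(C)(C)C2=C(O[Si](C(C)C)(C(C)C)C(C)C)C[C@H]1C | intermediate
8 | 9β-vinyl silyl enol ether | C=C[C@@H]1[C@@]2(C)CCCC(C)(C)C2=C(O[Si](C(C)C)(C(C)C)C(C)C)C[C@H]1C | intermediate
9 | trans-decalin-6-one (5α-H, 8α-methyl, 9β-vinyl, 10β-methyl) | C=C[C@@H]1[C@@]2(C)CCCC(C)(C)[C@@H]2C(=O)C[C@H]1C | intermediate
10 | trimethylsilyl enol ether (C6=C7) of 9 | C=C[C@@H]1[C@@]2(C)CCCC(C)(C)[C@@H]2C(O[Si](C)(C)C)=C[C@H]1C | intermediate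
11 | 7-en-6-one (8-methyl, 9β-vinyl, 5α-H) | C=C[C@@H]1[C@@]2(C)CCCC(C)(C)[C@@H]2C(=O)C=C1C | intermediate
12 | 7α,8α-epoxy-6-ketone | C=C[C@@H]1[C@@]2(C)CCCC(C)(C)[C@@H]2C(=O)[C@H]3O[C@]31C | intermediate
13 | 8α-hydroxy-8β-methyl-6-ketone | C=C[C@@H]1[C@@]2(C)CCCC(C)(C)[C@@H]2C(=O)C[C@@]1(C)O | intermediate
14 | 8α-triethylsilyloxy-6-ketone | C=C[C@@H]1[C@@]2(C)CCCC(C)(C)[C@@H]2C(=O)C[C@@]1(C)O[Si](CC)(CC)CC | intermediate
15 | 6α-alcohol (8α-OSiEt3, 9β-vinyl) | C=C[C@@H]1[C@@]2(C)CCCC(C)(C)[C@@H]2[C@@H](O)C[C@@]1(C)O[Si](CC)(CC)CC | intermediate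
16 | 6α-nitrite ester of 15 | C=C[C@@H]1[C@@]2(C)CCCC(C)(C)[C@@H]2[C@@H](ON=O)C[C@@]1(C)O[Si](CC)(CC)CC | intermediate
17 | 23-nitroso-6α-alcohol (4α-CH2NO) | C=C[C@@H]1[C@@]2(C)CCC[C@@](C)(CN=O)[C@@H]2[C@@H](O)C[C@@]1(C)O[Si](CC)(CC)CC | intermediate
18 | 6α-hydroxy C23 oxime (4α-CH=NOH, oxime geometry open) | C=C[C@@H]1[C@@]2(C)CCC[C@@](C)(C=NO)[C@@H]2[C@@H](O)C[C@@]1(C)O[Si](CC)(CC)CC | intermediate
19 | 6α,23-lactol (C23 epimers) | C=C[C@@H]1[C@@]2(C)CCC[C@@]3(C)C(O)O[C@@H](C[C@@]1(C)O[Si](CC)(CC)CC)[C@H]23 | intermediate
20 | 23-methoxy-6α,23-epoxide (methyl lactol acetal, C23 epimers) | C=C[C@@H]1[C@@]2(C)CCC[C@@]3(C)C(OC)O[C@@H](C[C@@]1(C)O[Si](CC)(CC)CC)[C@H]23 | intermediate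
21 | dimethyl (4R,5R)-2,2-dimethyl-1,3-dioxolane-4,5-dicarboxylate | COC(=O)[C@@H]1OC(C)(C)O[C@H]1C(=O)OC | starting material
22 | (4R,5R)-N4,N5-dimethoxy-N4,N5,2,2-tetramethyl-1,3-dioxolane-4,5-dicarboxamide | CON(C)C(=O)[C@@H]1OC(C)(C)O[C@H]1C(=O)N(C)OC | intermediate
23 | (4R,5R)-5-acetyl-N-methoxy-N,2,2-trimethyl-1,3-dioxolane-4-carboxamide | CC(=O)[C@@H]1OC(C)(C)O[C@H]1C(=O)N(C)OC | intermediate
24 | 1-[(4R,5R)-5-[methoxy(methyl)carbamoyl]-2,2-dimethyl-1,3-dioxolan-4-yl]ethenyl triflate | C=C(OS(=O)(=O)C(F)(F)F)[C@@H]1OC(C)(C)O[C@H]1C(=O)N(C)OC | intermediate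
25 | 1-methyl-1-propenylmagnesium bromide (E/Z mixture) | CC=C(C)[Mg]Br | starting material
26 | enol triflate enone (C16 ketone, 1-methylpropenyl group E/Z) | C=C(OS(=O)(=O)C(F)(F)F)[C@@H]1OC(C)(C)O[C@H]1C(=O)C(C)=CC | intermediate
27 | allylic alcohol (C16–OH syn to C15–O) | C=C(OS(=O)(=O)C(F)(F)F)[C@@H]1OC(C)(C)O[C@H]1[C@H](O)C(C)=CC | intermediate
28 | acryloyl chloride | C=CC(=O)Cl | starting material
29 | acrylate ester of 27 | C=C(OS(=O)(=O)C(F)(F)F)[C@@H]1OC(C)(C)O[C@H]1[C@H](OC(=O)C=C)C(C)=CC | intermediate
30 | butenolide enol triflate | C=C(OS(=O)(=O)C(F)(F)F)[C@@H]1OC(C)(C)O[C@H]1[C@@H]2OC(=O)C=C2C | intermediate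
31 | B-alkyl-9-BBN from 20 (boron on C12) | C(C[C@@H]1[C@@]2(C)CCC[C@@]3(C)C(OC)O[C@@H](C[C@@]1(C)O[Si](CC)(CC)CC)[C@H]23)B4C5CCCC4CCC5 | intermediate
32 | protected coupling product (14,15-acetonide, 8α-OSiEt3, methyl lactol acetal) | C=C(CC[C@@H]1[C@@]2(C)CCC[C@@]3(C)C(OC)O[C@@H](C[C@@]1(C)O[Si](CC)(CC)CC)[C@H]23)[C@@H]4OC(C)(C)O[C@H]4[C@@H]5OC(=O)C=C5C | intermediate
33 | CNP0156243.1 (4R,5R,6S,8R,9R,10S,14S,15R,16R) | C=C(CC[C@@H]1[C@@]2(C)CCC[C@@](C)(C=O)[C@@H]2[C@@H](O)C[C@@]1(C)O)[C@H](O)[C@@H](O)[C@@H]1OC(=O)C=C1C | target

**Step count and risks**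

Total steps: 23. Longest linear sequence: 16 steps (steps 1–14, 22, 23); the side-chain fragment takes 7 steps (15–21).

Step 4. The cycloaddition may stall because the diene cannot reach the s-cis geometry at the hindered C10 terminus, the siloxydiene may be protodesilylated by the acidic catalyst, or enantiocontrol may be eroded by competing endo and exo topologies or a non-selective stepwise closure. Fallback (known chemistry, setting out from 5 and 6 and returning at 7): the cycloaddition is run without asymmetric induction under the mixed aluminium Lewis acid AlBr3/AlMe3 in toluene/CH2Cl2, an activation established for hindered 1-(1-siloxyvinyl)cyclohexenes, which should give 7 as the racemate, that is together with the enantiomer of 7 F1. Condensation of the racemic aldehyde with (1R,2R)-N,N′-dimethyl-1,2-diphenylethane-1,2-diamine (4 Å molecular sieves, Et2O) should give the aminal of 7 F2 and the aminal of the enantiomer F3, which are diastereomers and are separated by chromatography. Brief treatment of F2 with dilute aqueous HCl in Et2O at 0 °C releases 7.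

Step 12. Capture of the C23 radical by nitric oxide may be inefficient (return to alcohol 15 or disproportionation to ketone 14), the alkoxy radical may fragment, or nitrosyl chloride may attack the vinyl group. Fallback (setting out from 15 and returning at 20, replacing steps 12–14): the hypoiodite reaction (Pb(OAc)4, I2, CaCO3, cyclohexane, visible light, reflux, excess reagent) generates the same 6α-alkoxy radical from an O–I bond and, after two successive hydrogen transfers from C23, should give the 23-iodo-6α,23-epoxide F4. This is solvolysed without isolation (AgOAc, MeOH) to the methyl acetal 20.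

Step 22. The aqueous base needed for boron-to-palladium transfer may epimerise C16 or open the butenolide, and transmetalation of the hindered borane may be slow. Fallback (setting out from 20 and returning at 32): hydroboration to 31 as before, then iodinolysis (I2, NaOMe, MeOH) should give the primary iodide F5. Zinc insertion (Zn dust, LiCl, THF) gives the alkylzinc iodide F6, which is coupled with 30 in a base-free Negishi reaction (Pd(PPh3)4, THF, rt) to give 32.

**Further compounds**

F1 | step 4 | enantiomer of 7 | O=C[C@H]1[C@]2(C)CCCC(C)(C)C2=C(O[Si](C(C)C)(C(C)C)C(C)C)C[C@@H]1C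
F2 | step 4 | aminal of 7 with (1R,2R)-N,N′-dimethyl-1,2-diphenylethane-1,2-diamine | CN3[C@H](c4ccccc4)[C@@H](c4ccccc4)N(C)C3[C@@H]1[C@@]2(C)CCCC(C)(C)C2=C(O[Si](C(C)C)(C(C)C)C(C)C)C[C@H]1C
F3 | step 4 | aminal of the enantiomer of 7 with the same diamine | CN3[C@H](c4ccccc4)[C@@H](c4ccccc4)N(C)C3[C@H]1[C@]2(C)CCCC(C)(C)C2=C(O[Si](C(C)C)(C(C)C)C(C)C)C[C@@H]1C
F4 | step 12 | 23-iodo-6α,23-epoxide (8α-OSiEt3, 9β-vinyl) | C=C[C@@H]1[C@@]2(C)CCC[C@@]3(C)C(I)O[C@@H](C[C@@]1(C)O[Si](CC)(CC)CC)[C@H]23
F5 | step 22 | primary C12 iodide from 20 | ICC[C@@H]1[C@@]2(C)CCC[C@@]3(C)C(OC)O[C@@H](C[C@@]1(C)O[Si](CC)(CC)CC)[C@H]23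
F6 | step 22 | C12 alkylzinc iodide | I[Zn]CC[C@@H]1[C@@]2(C)CCC[C@@]3(C)C(OC)O[C@@H](C[C@@]1(C)O[Si](CC)(CC)CC)[C@H]23
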